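**Plan**

- Numbering follows the quinolin-4(1H)-one (N1, C2–C4, C4a, C5–C8, C8a). The retrosynthesis removes both O-methyl groups, exchanges N1–OH for ring oxygen (pyridone to 4-pyranone) and opens O1–C2 to a 1,3,5-triketone.
- It then cuts C3–C4 (aldol of a symmetrical dihydroxyacetone acetonide, which brings C3, C2 and the CH2O carbon, onto a C4 aldehyde) and finally the carbocycle at C5–C6 and C4a–C8a.
- Enabling feature: the carbocycle holds the only stereocentre (C5) next to C4a, so C4(=O)–C4a–C5–octyl is the carbon chain of (E)-undec-2-enal, while the heteroatom-bearing fusion carbon C8a with C8, C7 and C6 is a 1-acyloxybutadiene oxygenated at its terminus.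
- Forward order: carbocycle first (cycloaddition), then the C3–C2–CH2O chain, then the oxygen heterocycle by cyclodehydration, then O-to-N exchange and two O-methylations.
- Stereochemistry: C5 (R) is set once, by the chiral amine catalyst in the cycloaddition; every other centre created on the way ends as an sp2 carbon.

Key step: step 1

Assumption: the (5R) catalyst is chosen from the usual shielding model of the iminium ion (benzyl over one face, diene on the other), and commercial 2, sold as an E/Z mixture, is used in excess because only the E isomer is expected to react as an s-cis diene.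

**Step 1**
Reactants: 1 (E)-undec-2-enal; 2 (E)-buta-1,3-dien-1-yl acetate
Product: 3 (1S,2R,6R)-2-acetoxy-6-octylcyclohex-3-ene-1-carbaldehyde (endo adduct)
Conditions: (5R)-5-benzyl-2,2,3-trimethylimidazolidin-4-one hydrochloride (20 mol %), 2 (3 equiv), MeNO2/H2O 95:5, 0 °C to rt; short silica plug, used at once
Reagents that add atoms: none
Why: Condensation of 1 with the amine salt gives an (E)-iminium ion of lowered LUMO energy that takes up the E isomer of 2 in a concerted but asynchronous [4+2] cycloaddition, the unsubstituted diene terminus bonding first to the β-carbon, and hydrolysis of the adduct iminium ion releases 3 and the catalyst. The closest known reaction type is the imidazolidinone-salt-catalysed enantioselective Diels–Alder reaction of enals with acyclic dienes, 1-acetoxybutadiene included. The six-membered carbocycle is closed in intermolecular [4+2] mode by the two bonds C5–C6 and C4a–C8a (adduct C6–C5 and C1–C2). Adduct C6 (later C5) is controlled by the catalyst, whose benzyl group covers one face of the iminium ion so that the diene adds to the open face and the (5R) catalyst gives the R centre; C1 is fixed trans to octyl by the E geometry of the enal and C2 cis to formyl by the endo transition state. The step needs facial selectivity only, since C1 and C2 become sp2 later and any exo adduct converges, and the ortho regiochemistry is secured by the acetoxy donor on the diene terminus that bonds to the α-carbon.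

**Step 2**
Reactants: 3 (1S,2R,6R)-2-acetoxy-6-octylcyclohex-3-ene-1-carbaldehyde
Product: 4 (1S,2R,6R)-2-acetoxy-6-octylcyclohexane-1-carbaldehyde
Conditions: H2 (1 atm), 5% Rh/Al2O3, EtOAc, rt
Reagents that add atoms: none
Why: Heterogeneous catalytic hydrogenation of the cis-disubstituted ring alkene, with Rh on alumina chosen because it saturates C=C without hydrogenolysis of the allylic C–O bond, without reducing the aldehyde and with little double-bond migration toward the octyl-bearing carbon; no stereocentre is formed and the adduct can no longer lose acetic acid to a conjugated dienal.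

**Step 3**
Reactants: 4 (1S,2R,6R)-2-acetoxy-6-octylcyclohexane-1-carbaldehyde; 5 2,2-dimethyl-1,3-dioxan-5-one
Product: 7 (1R,2R,3R)-2-[(2,2-dimethyl-5-oxo-1,3-dioxan-4-yl)(hydroxy)methyl]-3-octylcyclohexyl acetate (mixture at the two new centres), via lithium dioxinolate 6 (not isolated)
Conditions: 5, LiN(i-Pr)2, THF, −78 °C; then 4, −78 °C; AcOH, −78 °C
Reagents that add atoms: none
Why: Lithium-enolate aldol addition of a preformed ketone enolate to an α-branched aldehyde: because the dioxanone is symmetrical, C3, C2 and the CH2O carbon are attached in one C–C bond formation with no regiochemical choice, the aldehyde reacts far faster than the acetate at −78 °C, and the two new stereocentres (formed as a mixture) are later erased as sp2 carbons.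

**Step 4**
Reactants: 7 (1R,2R,3R)-2-[(2,2-dimethyl-5-oxo-1,3-dioxan-4-yl)(hydroxy)methyl]-3-octylcyclohexyl acetate
Product: 8 (1R,2S,3R)-2-(2,2-dimethyl-5-oxo-1,3-dioxane-4-carbonyl)-3-octylcyclohexyl acetate
Conditions: Dess–Martin periodinane, pyridine, CH2Cl2, 0 °C to rt
Reagents that add atoms: none
Why: Dess–Martin oxidation of the β-hydroxy ketone to the 1,3-diketone under pyridine-buffered, non-basic conditions that leave the β-acetoxy group and the acetonide in place.

**Step 5**
Reactants: 8 (1R,2S,3R)-2-(2,2-dimethyl-5-oxo-1,3-dioxane-4-carbonyl)-3-octylcyclohexyl acetate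
Product: 9 4-[(1S,2R,6R)-2-hydroxy-6-octylcyclohexane-1-carbonyl]-2,2-dimethyl-1,3-dioxan-5-one
Conditions: NaOMe (2.2 equiv), MeOH, 0 °C to rt; then AcOH (2.2 equiv), 0 °C
Reagents that add atoms: none
Why: Zemplén-type methanolysis of the secondary acetate: under methoxide the 1,3-diketone is held as its enolate, which shuts down both E1cB loss of acetate and retro-Claisen cleavage while the ester is transesterified.

**Step 6**
Reactants: 9 4-[(1S,2R,6R)-2-hydroxy-6-octylcyclohexane-1-carbonyl]-2,2-dimethyl-1,3-dioxan-5-one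
Product: 10 2,2-dimethyl-4-[(6R)-6-octyl-2-oxocyclohexane-1-carbonyl]-1,3-dioxan-5-one (enolised triketone)
Conditions: Dess–Martin periodinane, pyridine, CH2Cl2, 0 °C to rt; used crude
Reagents that add atoms: none
Why: Dess–Martin oxidation of the ring carbinol gives the 1,3,5-triketone, in which the octyl-bearing carbon is not α to any carbonyl and therefore keeps its configuration.

**Step 7**
Reactants: 10 2,2-dimethyl-4-[(6R)-6-octyl-2-oxocyclohexane-1-carbonyl]-1,3-dioxan-5-one
Product: 12 (5R)-3-hydroxy-2-(hydroxymethyl)-5-octyl-5,6,7,8-tetrahydro-4H-chromen-4-one, via acetonide-bridged pyranone 11 (not isolated)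
Conditions: CSA (10 mol %), 4 Å MS, CH2Cl2, rt; then 2 M HCl, THF, 50 °C
Reagents that add atoms: none
Why: Acid-catalysed cyclodehydration of a 1,3,5-triketone to a 4-pyranone (6-exo-trig attack of the C8a enol oxygen on the C2 ketone and loss of water, O-cyclisation being the acid-mediated pathway), run first without water so that the masked primary hydroxyl cannot close a furanone, followed by ordinary aqueous-acid hydrolysis of the isopropylidene acetal.

**Step 8**
Reactants: 12 (5R)-3-hydroxy-2-(hydroxymethyl)-5-octyl-5,6,7,8-tetrahydro-4H-chromen-4-one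
Product: 13 (5R)-2-(hydroxymethyl)-3-methoxy-5-octyl-5,6,7,8-tetrahydro-4H-chromen-4-one
Conditions: MeI (1.1 equiv), K2CO3, acetone, 40 °C
Reagents that add atoms: iodomethane, CI
Why: Williamson methylation under carbonate conditions, selective for the acidic enolic 3-hydroxyl of a 3-hydroxy-4-pyranone (pKa near 9) over the primary alcohol, as in the O-methylation of kojic acid.

**Step 9**
Reactants: 13 (5R)-2-(hydroxymethyl)-3-methoxy-5-octyl-5,6,7,8-tetrahydro-4H-chromen-4-one
Product: 14 (5R)-1-hydroxy-2-(hydroxymethyl)-3-methoxy-5-octyl-5,6,7,8-tetrahydroquinolin-4(1H)-one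
Conditions: NH2OH·HCl (5 equiv), NaOAc (5 equiv), EtOH/H2O 1:1, 80 °C
Reagents that add atoms: hydroxylamine hydrochloride, Cl.NO
Why: Pyranone-to-pyridone exchange with hydroxylamine (conjugate addition of nitrogen at C2 or C8a, ring opening, recyclisation through nitrogen and loss of water), the known route from 3-alkoxy-4-pyranones to 1-hydroxy-4-pyridones, which does not touch C5.

**Step 10**
Reactants: 14 (5R)-1-hydroxy-2-(hydroxymethyl)-3-methoxy-5-octyl-5,6,7,8-tetrahydroquinolin-4(1H)-one
Product: 15 (5R)-2-(hydroxymethyl)-1,3-dimethoxy-5-octyl-5,6,7,8-tetrahydroquinolin-4(1H)-one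
Conditions: MeI (1.1 equiv), K2CO3, DMF, rt
Reagents that add atoms: iodomethane, CI
Why: O-Alkylation of the N-hydroxy group (hydroxamic-acid-like, pKa near 6) with MeI and carbonate, a reaction known to give 1-alkoxy-4-pyridones, which leaves the far less acidic primary alcohol free.

**Compound list**

1 | (E)-undec-2-enal | CCCCCCCC/C=C/C=O | starting material
2 | (E)-buta-1,3-dien-1-yl acetate | CC(=O)O/C=C/C=C | starting material
3 | (1S,2R,6R)-2-acetoxy-6-octylcyclohex-3-ene-1-carbaldehyde | CCCCCCCC[C@@H]1CC=C[C@@H](OC(C)=O)[C@H]1C=O | intermediate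
4 | (1S,2R,6R)-2-acetoxy-6-octylcyclohexane-1-carbaldehyde | CCCCCCCC[C@@H]1CCC[C@@H](OC(C)=O)[C@H]1C=O | intermediate
5 | 2,2-dimethyl-1,3-dioxan-5-one | CC1(C)OCC(=O)CO1 | starting material
6 | lithium 2,2-dimethyl-4H-1,3-dioxin-5-olate (lithium enolate of 5) | [Li+].[O-]C1=COC(C)(C)OC1 | intermediate
7 | (1R,2R,3R)-2-[(2,2-dimethyl-5-oxo-1,3-dioxan-4-yl)(hydroxy)methyl]-3-octylcyclohexyl acetate, mixture at the carbinol carbon and at dioxane C4 | CCCCCCCC[C@@H]1CCC[C@@H](OC(C)=O)[C@H]1C(O)C1OC(C)(C)OCC1=O | intermediate
8 | (1R,2S,3R)-2-(2,2-dimethyl-5-oxo-1,3-dioxane-4-carbonyl)-3-octylcyclohexyl acetate, dioxane C4 undefined (enolisable) | CCCCCCCC[C@@H]1CCC[C@@H](OC(C)=O)[C@H]1C(=O)C1OC(C)(C)OCC1=O | intermediate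
9 | 4-[(1S,2R,6R)-2-hydroxy-6-octylcyclohexane-1-carbonyl]-2,2-dimethyl-1,3-dioxan-5-one, dioxane C4 undefined | CCCCCCCC[C@@H]1CCC[C@@H](O)[C@H]1C(=O)C1OC(C)(C)OCC1=O | intermediate
10 | 2,2-dimethyl-4-[(6R)-6-octyl-2-oxocyclohexane-1-carbonyl]-1,3-dioxan-5-one, enolisable centres undefined | CCCCCCCC[C@@H]1CCCC(=O)C1C(=O)C1OC(C)(C)OCC1=O | intermediate
11 | isopropylidene acetal of 12, the acetonide bridging the 3-oxygen and the oxygen of the 2-CH2O group | CCCCCCCC[C@@H]1CCCc2c1c(=O)c1OC(C)(C)OCc1o2 | intermediate
12 | (5R)-3-hydroxy-2-(hydroxymethyl)-5-octyl-5,6,7,8-tetrahydro-4H-chromen-4-one | CCCCCCCC[C@@H]1CCCc2c1c(=O)c(O)c(CO)o2 | intermediate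
13 | (5R)-2-(hydroxymethyl)-3-methoxy-5-octyl-5,6,7,8-tetrahydro-4H-chromen-4-one | CCCCCCCC[C@@H]1CCCc2c1c(=O)c(OC)c(CO)o2 | intermediate
14 | (5R)-1-hydroxy-2-(hydroxymethyl)-3-methoxy-5-octyl-5,6,7,8-tetrahydroquinolin-4(1H)-one | CCCCCCCC[C@@H]1CCCc2c1c(=O)c(OC)c(CO)n2O | intermediate
15 | (5R)-2-(hydroxymethyl)-1,3-dimethoxy-5-octyl-5,6,7,8-tetrahydroquinolin-4(1H)-one (CNP0118952.1) | CCCCCCCC[C@@H]1CCCc2c1c(=O)c(OC)c(CO)n2OC | target

**Step count and risks**

Total step count: 10. Longest linear sequence: 10 steps (1 to 15).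

Steps most likely to fail:

1. Step 1. The β-alkyl iminium ion may add the weakly nucleophilic acetoxydiene so slowly that hydrolysis of the diene and amine-promoted loss of acetic acid from the adduct compete. The fallback keeps the same two ring bonds but moves to an auxiliary-controlled, Lewis-acid-promoted cycloaddition. It sets out from 1 and rejoins the route at 4.
   - Pinnick oxidation of 1 (NaClO2, NaH2PO4, 2-methylbut-2-ene) would give (E)-undec-2-enoic acid F1.
   - Its pivaloyl mixed anhydride and the lithium salt of (R)-4-benzyloxazolidin-2-one would give (R)-4-benzyl-3-[(E)-undec-2-enoyl]oxazolidin-2-one F2.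
   - Et2AlCl in CH2Cl2 at low temperature would hold F2 as the chelated s-cis dienophile, and 2 would add anti to the benzyl group to give the imide adduct F3.
   - Hydrogenation over Rh/Al2O3 would give the saturated imide F4.
   - LiSEt would cleave the auxiliary to give the S-ethyl thioester F5.
   - Fukuyama reduction (Et3SiH, Pd/C) would give aldehyde 4.

2. Step 9. Attack of hydroxylamine at the fully substituted C2 and C8a positions may be slow, and ring-opened intermediates may be diverted to oximes or isoxazoles. The fallback introduces nitrogen first and the N–O bond afterwards. It sets out from 13 and rejoins at 14.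
   - Aqueous NH3 in EtOH (sealed tube) would give the NH-pyridone F6.
   - BnBr with Ag2CO3 in toluene would alkylate the 4-oxygen to give the 4-benzyloxypyridine F7.
   - mCPBA would give the N-oxide F8.
   - Hydrogenolysis of the benzyl ether (H2, Pd/C) would unveil the 1-hydroxy-4-pyridone 14.

3. Step 6. The δ-hydroxy-β-diketone may close to its cyclic hemiketal and dehydrate faster than the carbinol is oxidised. The fallback reverses the order of ring closure and oxidation. It sets out from 9 and rejoins at 11.
   - CSA in CH2Cl2 would drive that closure on purpose to the cis-fused dihydropyranone F9.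
   - Dehydrogenation across C4a–C8a with DDQ in dioxane (the chromanone-to-chromone type of oxidation) would give 11, which is hydrolysed as in the second stage of step 7.

**Further compounds**

F1 | step 1 | (E)-undec-2-enoic acid | CCCCCCCC/C=C/C(=O)O
F2 | step 1 | (R)-4-benzyl-3-[(E)-undec-2-enoyl]oxazolidin-2-one | CCCCCCCC/C=C/C(=O)N1[C@H](Cc2ccccc2)COC1=O
F3 | step 1 | (R)-4-benzyl-3-[(1S,2R,6R)-2-acetoxy-6-octylcyclohex-3-ene-1-carbonyl]oxazolidin-2-one | CCCCCCCC[C@@H]1CC=C[C@@H](OC(C)=O)[C@H]1C(=O)N1[C@H](Cc2ccccc2)COC1=O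
F4 | step 1 | (R)-4-benzyl-3-[(1S,2R,6R)-2-acetoxy-6-octylcyclohexane-1-carbonyl]oxazolidin-2-one | CCCCCCCC[C@@H]1CCC[C@@H](OC(C)=O)[C@H]1C(=O)N1[C@H](Cc2ccccc2)COC1=O
F5 | step 1 | S-ethyl (1S,2R,6R)-2-acetoxy-6-octylcyclohexane-1-carbothioate | CCCCCCCC[C@@H]1CCC[C@@H](OC(C)=O)[C@H]1C(=O)SCC
F6 | step 9 | (5R)-2-(hydroxymethyl)-3-methoxy-5-octyl-5,6,7,8-tetrahydroquinolin-4(1H)-one | CCCCCCCC[C@@H]1CCCc2c1c(=O)c(OC)c(CO)[nH]2
F7 | step 9 | [(5R)-4-(benzyloxy)-3-methoxy-5-octyl-5,6,7,8-tetrahydroquinolin-2-yl]methanol | CCCCCCCC[C@@H]1CCCc2c1c(OCc1ccccc1)c(OC)c(CO)n2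
F8 | step 9 | (5R)-4-(benzyloxy)-2-(hydroxymethyl)-3-methoxy-5-octyl-5,6,7,8-tetrahydroquinoline 1-oxide | CCCCCCCC[C@@H]1CCCc2c1c(OCc1ccccc1)c(OC)c(CO)[n+]2[O-]
F9 | step 6 | cis-fused isopropylidene acetal of (5R)-3-hydroxy-2-(hydroxymethyl)-5-octyl-4a,5,6,7,8,8a-hexahydro-4H-chromen-4-one | CCCCCCCC[C@@H]1CCC[C@H]2OC3=C(OC(C)(C)OC3)C(=O)[C@@H]12
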